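**Plan**

Atom numbers follow the labdane skeleton: ring A is C1–C5 and C10, ring B is C5–C10, and the side chain leaves C9 through C11 and C12.
- Cuts, in retrosynthetic order: the butenolide (Sonogashira coupling with lactonisation), C12–C13 (B-alkyl Suzuki–Miyaura coupling), C9–C11 (Stille coupling of a C9 enol triflate), then C7–C8 and C5–C10 together, which opens ring B and ring A to an acyclic keto-enal.
- Enabling feature: in ring B, C9 lies between C8 and C10, so a C9 ketone makes both of them donor carbons. The opposite three carbons C5–C6–C7 are an enal (C5 acceptor, C7 carbonyl). The C1–C4 chain of ring A, with quaternary C4 next to C5, tethers donor C10 to acceptor C5.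
- Forward order: two alkylations and a formyl-olefination build the chain (steps 1–5). One amine-catalysed Michael/aldol-condensation cascade closes ring A and then ring B (step 6). The C9 carbonyl then leaves as the C8=C9 enol triflate (step 7), and the side chain and butenolide follow (steps 8–14).
- Stereochemistry: C5 and C10 arise together in step 6, trans through a chair transition state, with the absolute sense from a chiral primary amine. The 13E alkene comes from a (Z)-iodo-enoate coupled with retention, and the (Z)-ylidene butenolide from anti addition in the 5-exo-dig lactonisation.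

Key step: step 6

Assumption: the quinine-derived amine is written for step 6; which pseudo-enantiomer of this catalyst leads to the (4aS,8aS) series cannot be derived from a reliable model and is fixed in the first run, the quinidine-derived catalyst being used if the sense is opposite.

**Route**

Step 1
Reactants: 1 isobutyronitrile; 2 1,3-dibromopropane
Product: 3 5-bromo-2,2-dimethylpentanenitrile
Conditions: LiN(i-Pr)2, THF, −78 °C; then 2 (3 equiv), −78 °C → rt
Reagents that add atoms: none
Why: alkylation of the nitrile-stabilised tertiary carbanion with excess dibromide; the product has no α-hydrogen and cannot be alkylated again.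

Step 2
Reactants: 4 pentan-3-one; 5 N,N-dimethylhydrazine
Product: 6 pentan-3-one N,N-dimethylhydrazone
Conditions: AcOH (cat.), EtOH, reflux
Reagents that add atoms: none
Why: hydrazone condensation; the hydrazone is the handle for the alkylation in step 3 and masks the ketone through steps 4 and 5.

Step 3
Reactants: 6 pentan-3-one N,N-dimethylhydrazone; 3 5-bromo-2,2-dimethylpentanenitrile
Product: 7 7-(2,2-dimethylhydrazinylidene)-2,2,6-trimethylnonanenitrile
Conditions: LiN(i-Pr)2, THF, 0 °C; then 3, −78 °C → rt
Reagents that add atoms: none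
Why: α-alkylation of the lithiated hydrazone (aza-enolate) with a primary bromide should form the C1–C10 bond; the new stereocentre is racemic and is erased in step 6.

Step 4
Reactants: 7 7-(2,2-dimethylhydrazinylidene)-2,2,6-trimethylnonanenitrile
Product: 8 7-(2,2-dimethylhydrazinylidene)-2,2,6-trimethylnonanal
Conditions: i-Bu2AlH (1.2 equiv), CH2Cl2, −78 → −20 °C; then aq. potassium sodium tartrate
Reagents that add atoms: water, O
Why: partial reduction of the tertiary nitrile to the N-aluminio aldimine, hydrolysed on neutral work-up; the electron-rich dialkylhydrazone C=N should not be reduced at low temperature.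

Step 5
Reactants: 8 7-(2,2-dimethylhydrazinylidene)-2,2,6-trimethylnonanal; 9 diethyl [(E)-2-(cyclohexylamino)ethenyl]phosphonate
Product: 11 (2E)-4,4,8-trimethyl-9-oxoundec-2-enal, via unsaturated aldimine 10 (not isolated)
Conditions: NaH, THF, 0 °C → rt; then aq. (CO2H)2, Et2O, rt
Reagents that add atoms: water, O
Why: Horner–Wadsworth–Emmons formyl-olefination of the non-enolisable α-quaternary aldehyde should give the (E)-unsaturated aldimine, which cannot be homologated again; two-phase oxalic acid hydrolysis then frees the enal and the ketone together.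

Step 6
Reactants: 11 (2E)-4,4,8-trimethyl-9-oxoundec-2-enal
Product: 13 (4aS,8aS)-2,5,5,8a-tetramethyl-4a,5,6,7,8,8a-hexahydronaphthalen-1(4H)-one, via keto aldehyde 12 (not isolated)
Conditions: 9-amino-9-deoxy-epi-quinine (20 mol%), CF3CO2H (40 mol%), PhMe (0.05 M), 40 °C, then 70 °C
Reagents that add atoms: none
Why: Proposed new method: the primary amine should condense reversibly with both carbonyl groups, so that the more substituted secondary enamine of the ketone (C9=C10) adds through C10 to C5 of the unsaturated iminium ion (Michael addition), and after proton transfer the enamine on the other side (C8=C9) attacks the C7 iminium carbon (Mannich-type aldol step) and loses the amine to give the C7=C8 enone; the closest known reaction types are the amine-catalysed Michael/aldol-condensation (Robinson-type, formal 3+3) annulation of ketones with enals and the primary-amine-catalysed Michael addition of α-branched cyclic ketones that creates quaternary carbons. Ring A closes in a 6-exo-trig mode with the enamine double bond exocyclic (enolexo), ring B in a 6-exo-trig mode with the enamine double bond inside the forming ring (enolendo). C5 and C10 are set together in the first bond formation: in a chair transition state of the forming ring A the arm at C10 that carries C9 and the arm at C5 that carries C6 lie equatorial and the C10 methyl axial, which gives the trans ring fusion, while the chiral amine on both reacting termini selects one of the two mirror-image chairs. The step needs C10 and not C8 to act as the first donor and C5 and not C7 as the first acceptor; ring size secures both, since only the C10-to-C5 mode closes a six-membered ring whereas the others need eight- or ten-membered rings. The quaternary C4 next to C5 leaves the enal without a γ-hydrogen, so that no dienamine or self-condensation path competes, and its gem-dimethyl group favours the folded conformer. Dilution keeps intermolecular aldol reactions down.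

Step 7
Reactants: 13 (4aS,8aS)-2,5,5,8a-tetramethyl-4a,5,6,7,8,8a-hexahydronaphthalen-1(4H)-one
Product: 15 (4aS,8aS)-2,5,5,8a-tetramethyl-3,4,4a,5,6,7,8,8a-octahydronaphthalen-1-yl trifluoromethanesulfonate, via lithium enolate 14 (not isolated)
Conditions: Li[(s-Bu)3BH], THF, −78 °C; then N-(5-chloropyridin-2-yl)bis(trifluoromethanesulfonimide), −78 → 0 °C; aq. work-up
Reagents that add atoms: N-(5-chloropyridin-2-yl)bis(trifluoromethanesulfonimide), FC(F)(F)S(=O)(=O)N(c1ccc(Cl)cn1)S(=O)(=O)C(F)(F)F
Why: conjugate hydride addition to the β-unsubstituted 2-methylcyclohexenone unit should give the C8=C9 enolate only (C10 is quaternary), and O-triflation fixes the tetrasubstituted C8=C9 double bond of the target without creating a stereocentre at C8.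

Step 8
Reactants: 15 (4aS,8aS)-2,5,5,8a-tetramethyl-3,4,4a,5,6,7,8,8a-octahydronaphthalen-1-yl trifluoromethanesulfonate
Product: 16 (4aS,8aS)-1-ethenyl-2,5,5,8a-tetramethyl-3,4,4a,5,6,7,8,8a-octahydronaphthalene
Conditions: Pd(PPh3)4 (5 mol%), LiCl (3 equiv), THF, 65 °C
Reagents that add atoms: tributyl(vinyl)stannane, C=C[Sn](CCCC)(CCCC)CCCC
Why: Stille coupling of a cyclohexenyl triflate with a vinylstannane, with chloride assisting transmetalation; it should install C11 and C12 with the ring double bond left in place.

Step 9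
Reactants: 17 3-[tri(propan-2-yl)silyl]prop-2-ynal; 18 ethyl (triphenyl-λ5-phosphanylidene)acetate
Product: 20 ethyl (2Z)-2-iodo-5-[tri(propan-2-yl)silyl]pent-2-en-4-ynoate, via iodo ylide 19 (not isolated)
Conditions: N-iodosuccinimide, CH2Cl2, −20 °C; then 17, rt
Reagents that add atoms: N-iodosuccinimide, O=C1CCC(=O)N1I
Why: Wittig reaction of the α-iodo stabilised ylide formed in the flask; such ylides should place the ester trans to the aldehyde-derived substituent, which gives the (Z)-iodo-enoate.

Step 10
Reactants: 16 (4aS,8aS)-1-ethenyl-2,5,5,8a-tetramethyl-3,4,4a,5,6,7,8,8a-octahydronaphthalene; 20 ethyl (2Z)-2-iodo-5-[tri(propan-2-yl)silyl]pent-2-en-4-ynoate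
Product: 22 ethyl (2E)-2-{2-[(4aS,8aS)-2,5,5,8a-tetramethyl-3,4,4a,5,6,7,8,8a-octahydronaphthalen-1-yl]ethyl}-5-[tri(propan-2-yl)silyl]pent-2-en-4-ynoate, via alkylborane 21 (not isolated)
Conditions: 9-BBN-H, THF, rt; then 20, PdCl2(dppf) (5 mol%), AsPh3, Cs2CO3, DMF/H2O, rt
Reagents that add atoms: none
Why: anti-Markovnikov hydroboration of the only monosubstituted alkene (the tetrasubstituted ring alkene is inert), then B-alkyl Suzuki–Miyaura coupling with the α-iodo enoate; coupling with retention should put C12 cis to the alkynyl group, which is the 13E geometry.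

Step 11
Reactants: 22 the enyne ester
Product: 23 (2E)-2-{2-[(4aS,8aS)-2,5,5,8a-tetramethyl-3,4,4a,5,6,7,8,8a-octahydronaphthalen-1-yl]ethyl}-5-[tri(propan-2-yl)silyl]pent-2-en-4-yn-1-ol
Conditions: i-Bu2AlH (2.5 equiv), CH2Cl2, −78 °C
Reagents that add atoms: none
Why: 1,2-reduction of the conjugated ester to the allylic alcohol; the silyl alkyne and both alkenes should be untouched.

Step 12
Reactants: 23 the silylated enynol
Product: 24 (2E)-2-{2-[(4aS,8aS)-2,5,5,8a-tetramethyl-3,4,4a,5,6,7,8,8a-octahydronaphthalen-1-yl]ethyl}pent-2-en-4-yn-1-ol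
Conditions: Bu4NF, THF, 0 °C
Reagents that add atoms: none
Why: fluoride-induced C-desilylation of the alkynylsilane should free the terminal alkyne for step 14.

Step 13
Reactants: 25 but-2-ynoic acid
Product: 26 (2Z)-3-iodobut-2-enoic acid
Conditions: NaI, AcOH, 115 °C
Reagents that add atoms: sodium iodide, [Na+].[I-]
Why: anti hydroiodination of the ynoic acid should place iodine cis to the carboxyl group, as the lactonisation in step 14 requires.

Step 14
Reactants: 24 the terminal enynol; 26 (2Z)-3-iodobut-2-enoic acid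
Product: 28 (5Z)-5-{(2E)-3-(hydroxymethyl)-5-[(4aS,8aS)-2,5,5,8a-tetramethyl-3,4,4a,5,6,7,8,8a-octahydronaphthalen-1-yl]pent-2-en-1-ylidene}-4-methylfuran-2(5H)-one, via enynoic acid 27 (not isolated)
Conditions: PdCl2(PPh3)2 (5 mol%), CuI (10 mol%), Et3N, MeCN, rt
Reagents that add atoms: none
Why: Sonogashira coupling followed in the same flask by 5-exo-dig anti addition of the cis carboxylate to the palladium-activated alkyne and protonolysis, which should give the (Z)-ylidene butenolide; the free allylic alcohol is tolerated.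

**Compound list**

1 | isobutyronitrile | CC(C)C#N | starting material
2 | 1,3-dibromopropane | BrCCCBr | starting material
3 | 5-bromo-2,2-dimethylpentanenitrile | N#CC(C)(C)CCCBr | intermediate
4 | pentan-3-one | CCC(=O)CC | starting material
5 | N,N-dimethylhydrazine | CN(C)N | starting material
6 | pentan-3-one N,N-dimethylhydrazone | CCC(CC)=NN(C)C | intermediate
7 | 7-(2,2-dimethylhydrazinylidene)-2,2,6-trimethylnonanenitrile (racemic at C6) | CCC(=NN(C)C)C(C)CCCC(C)(C)C#N | intermediate
8 | 7-(2,2-dimethylhydrazinylidene)-2,2,6-trimethylnonanal (racemic at C6) | CCC(=NN(C)C)C(C)CCCC(C)(C)C=O | intermediate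
9 | diethyl [(E)-2-(cyclohexylamino)ethenyl]phosphonate | CCOP(=O)(OCC)/C=C/NC1CCCCC1 | starting material
10 | (2E)-N-cyclohexyl-9-(2,2-dimethylhydrazinylidene)-4,4,8-trimethylundec-2-en-1-imine (racemic at C8) | CCC(=NN(C)C)C(C)CCCC(C)(C)/C=C/C=NC1CCCCC1 | intermediate (not isolated)
11 | (2E)-4,4,8-trimethyl-9-oxoundec-2-enal (racemic at C8) | CCC(=O)C(C)CCCC(C)(C)/C=C/C=O | intermediate
12 | 2-[(1S,2S)-2,6,6-trimethyl-2-propanoylcyclohexyl]acetaldehyde | O=CC[C@H]1C(C)(C)CCC[C@]1(C)C(=O)CC | intermediate (not isolated)
13 | (4aS,8aS)-2,5,5,8a-tetramethyl-4a,5,6,7,8,8a-hexahydronaphthalen-1(4H)-one | CC1=CC[C@H]2C(C)(C)CCC[C@]2(C)C1=O | intermediate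
14 | lithium (4aS,8aS)-2,5,5,8a-tetramethyl-3,4,4a,5,6,7,8,8a-octahydronaphthalen-1-olate | [Li+].[O-]C1=C(C)CC[C@H]2C(C)(C)CCC[C@]12C | intermediate (not isolated)
15 | (4aS,8aS)-2,5,5,8a-tetramethyl-3,4,4a,5,6,7,8,8a-octahydronaphthalen-1-yl trifluoromethanesulfonate | FC(F)(F)S(=O)(=O)OC1=C(C)CC[C@H]2C(C)(C)CCC[C@]12C | intermediate
16 | (4aS,8aS)-1-ethenyl-2,5,5,8a-tetramethyl-3,4,4a,5,6,7,8,8a-octahydronaphthalene | C=CC1=C(C)CC[C@H]2C(C)(C)CCC[C@]12C | intermediate
17 | 3-[tri(propan-2-yl)silyl]prop-2-ynal | O=CC#C[Si](C(C)C)(C(C)C)C(C)C | starting material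
18 | ethyl (triphenyl-λ5-phosphanylidene)acetate | CCOC(=O)C=P(c1ccccc1)(c1ccccc1)c1ccccc1 | starting material
19 | ethyl iodo(triphenyl-λ5-phosphanylidene)acetate | CCOC(=O)C(I)=P(c1ccccc1)(c1ccccc1)c1ccccc1 | intermediate (not isolated)
20 | ethyl (2Z)-2-iodo-5-[tri(propan-2-yl)silyl]pent-2-en-4-ynoate | CCOC(=O)/C(I)=C/C#C[Si](C(C)C)(C(C)C)C(C)C | intermediate
21 | 9-{2-[(4aS,8aS)-2,5,5,8a-tetramethyl-3,4,4a,5,6,7,8,8a-octahydronaphthalen-1-yl]ethyl}-9-borabicyclo[3.3.1]nonane | C1CCC2CCCC1B2CCC3=C(C)CC[C@H]4C(C)(C)CCC[C@]34C | intermediate (not isolated)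
22 | ethyl (2E)-2-{2-[(4aS,8aS)-2,5,5,8a-tetramethyl-3,4,4a,5,6,7,8,8a-octahydronaphthalen-1-yl]ethyl}-5-[tri(propan-2-yl)silyl]pent-2-en-4-ynoate | CCOC(=O)/C(CCC1=C(C)CC[C@H]2C(C)(C)CCC[C@]12C)=C/C#C[Si](C(C)C)(C(C)C)C(C)C | intermediate
23 | (2E)-2-{2-[(4aS,8aS)-2,5,5,8a-tetramethyl-3,4,4a,5,6,7,8,8a-octahydronaphthalen-1-yl]ethyl}-5-[tri(propan-2-yl)silyl]pent-2-en-4-yn-1-ol | OC/C(CCC1=C(C)CC[C@H]2C(C)(C)CCC[C@]12C)=C/C#C[Si](C(C)C)(C(C)C)C(C)C | intermediate
24 | (2E)-2-{2-[(4aS,8aS)-2,5,5,8a-tetramethyl-3,4,4a,5,6,7,8,8a-octahydronaphthalen-1-yl]ethyl}pent-2-en-4-yn-1-ol | OC/C(CCC1=C(C)CC[C@H]2C(C)(C)CCC[C@]12C)=C/C#C | intermediate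
25 | but-2-ynoic acid | CC#CC(=O)O | starting material
26 | (2Z)-3-iodobut-2-enoic acid | C/C(I)=C/C(=O)O | intermediate
27 | (2Z,6E)-7-(hydroxymethyl)-3-methyl-9-[(4aS,8aS)-2,5,5,8a-tetramethyl-3,4,4a,5,6,7,8,8a-octahydronaphthalen-1-yl]nona-2,6-dien-4-ynoic acid | OC(=O)/C=C(/C)C#C/C=C(/CO)CCC1=C(C)CC[C@H]2C(C)(C)CCC[C@]12C | intermediate (not isolated)
28 | (5Z)-5-{(2E)-3-(hydroxymethyl)-5-[(4aS,8aS)-2,5,5,8a-tetramethyl-3,4,4a,5,6,7,8,8a-octahydronaphthalen-1-yl]pent-2-en-1-ylidene}-4-methylfuran-2(5H)-one | CC1=CC(=O)O/C1=C\C=C(\CO)CCC1=C(C)CC[C@H]2C(C)(C)CCC[C@]12C | target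

**Totals and risks**

Total step count: 14. Longest linear sequence: 11 steps (step 1 or 2, then 3, 4, 5, 6, 7, 8, 10, 11, 12, 14).

Steps most likely to fail:

1. Step 6. The hindered ketone may form its enamine too slowly, the enantiofacial preference may be too small or of the wrong sense, and some material may leak to the cis ring fusion. The fallback replaces asymmetric catalysis by resolution. From 11, acid catalysis (p-TsOH, PhMe, 80 °C, azeotropic removal of water) should effect the same Michael/aldol condensation through the more substituted enol, as in acid-catalysed Robinson annulations, to give the racemic enone F1. Addition of lithiated (S)-N,S-dimethyl-S-phenylsulfoximine (n-BuLi, THF, −78 °C) to its carbonyl group should give two diastereomers, the β-hydroxy sulfoximine of the (4aS,8aS) ketone F2 and the β-hydroxy sulfoximine of the mirror-image ketone F3, to be separated by chromatography. The carbinol configuration written for them assumes attack anti to the angular methyl group. Thermolysis of F2 (PhMe, 110 °C) releases the sulfoximine and rejoins the route at 13.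

2. Step 8. Oxidative addition and transmetalation at the tetrasubstituted C9 triflate, flanked by the quaternary C10 and the C8 methyl group, may be too slow, and reduction or hydrolysis of the triflate may win. The fallback brings in C11 by carbonylation, which is less sensitive to hindrance, and C12 by olefination. From 15, methoxycarbonylation (Pd(OAc)2, PPh3, CO, MeOH, Et3N, DMF, 60 °C) should give the methyl ester F4. Reduction with i-Bu2AlH gives the allylic alcohol F5, oxidation with MnO2 the aldehyde F6, and Wittig methylenation (Ph3P=CH2, THF) rejoins the route at 16.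

3. Step 10. Hydroboration of the twisted, hindered diene may be incomplete or unselective, and the alkylborane may suffer protodeboronation or β-hydride elimination before it couples. The fallback forms the C13=C14 double bond by olefination in place of the C12–C13 cross-coupling. From 16, hydroboration–oxidation (9-BBN-H, then NaOH, H2O2) should give the primary alcohol F7. I2, PPh3 and imidazole convert it into the iodide F8, and alkylation of triethyl phosphonoacetate (NaH, DMSO) gives the phosphonate F9. Its Horner–Wadsworth–Emmons reaction with 17 (NaH, THF) should favour the ester trans to the alkynyl group and rejoins the route at 22.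

Further compounds
F1 | step 6 | racemic 2,5,5,8a-tetramethyl-4a,5,6,7,8,8a-hexahydronaphthalen-1(4H)-one, (4aS,8aS) and (4aR,8aR) | CC1=CC[C@H]2C(C)(C)CCC[C@]2(C)C1=O.CC1=CC[C@@H]2C(C)(C)CCC[C@@]2(C)C1=O
F2 | step 6 | (1S,4aS,8aS)-2,5,5,8a-tetramethyl-1-{[(S)-N-methyl-S-phenylsulfonimidoyl]methyl}-1,4,4a,5,6,7,8,8a-octahydronaphthalen-1-ol | CC1=CC[C@H]2C(C)(C)CCC[C@]2(C)[C@]1(O)C[S@@](=O)(=NC)c3ccccc3
F3 | step 6 | (1R,4aR,8aR)-2,5,5,8a-tetramethyl-1-{[(S)-N-methyl-S-phenylsulfonimidoyl]methyl}-1,4,4a,5,6,7,8,8a-octahydronaphthalen-1-ol | CC1=CC[C@@H]2C(C)(C)CCC[C@@]2(C)[C@@]1(O)C[S@@](=O)(=NC)c3ccccc3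
F4 | step 8 | methyl (4aS,8aS)-2,5,5,8a-tetramethyl-3,4,4a,5,6,7,8,8a-octahydronaphthalene-1-carboxylate | COC(=O)C1=C(C)CC[C@H]2C(C)(C)CCC[C@]12C
F5 | step 8 | [(4aS,8aS)-2,5,5,8a-tetramethyl-3,4,4a,5,6,7,8,8a-octahydronaphthalen-1-yl]methanol | OCC1=C(C)CC[C@H]2C(C)(C)CCC[C@]12C
F6 | step 8 | (4aS,8aS)-2,5,5,8a-tetramethyl-3,4,4a,5,6,7,8,8a-octahydronaphthalene-1-carbaldehyde | O=CC1=C(C)CC[C@H]2C(C)(C)CCC[C@]12C
F7 | step 10 | 2-[(4aS,8aS)-2,5,5,8a-tetramethyl-3,4,4a,5,6,7,8,8a-octahydronaphthalen-1-yl]ethan-1-ol | OCCC1=C(C)CC[C@H]2C(C)(C)CCC[C@]12C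
F8 | step 10 | (4aS,8aS)-1-(2-iodoethyl)-2,5,5,8a-tetramethyl-3,4,4a,5,6,7,8,8a-octahydronaphthalene | ICCC1=C(C)CC[C@H]2C(C)(C)CCC[C@]12C
F9 | step 10 | ethyl 2-(diethoxyphosphoryl)-4-[(4aS,8aS)-2,5,5,8a-tetramethyl-3,4,4a,5,6,7,8,8a-octahydronaphthalen-1-yl]butanoate | CCOC(=O)C(CCC1=C(C)CC[C@H]2C(C)(C)CCC[C@]12C)P(=O)(OCC)OCC
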